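**Retrosynthetic overview**

1. Numbering used throughout: lactone O1, C2 (C=O), C3, C4 (CHOH), C5 (quaternary), then side-chain C6 (CH2) and C7 (carbinol). Enabling feature: on the five-membered lactone ring the C4 hydroxyl and the ring oxygen O1 on C5 are anti across C4–C5, while C3 and C6 are syn. This is the imprint of an anti opening, at tertiary C5, of the epoxide of a (Z)-C4=C5 olefin by the C2 carboxyl.
2. Key disconnection O1–C5: open-chain (3Z,6R)-hydroxy acid 9 undergoes, in one flask, catalytic asymmetric epoxidation (sets C4 and C5) and 5-endo epoxide-opening lactonisation; the butanolide is the last ring made.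
3. Because C3 and C6 are cis on that olefin, C2–C3–C4=C5–C6–C7 folds back into a six-membered carbocycle, cyclohexenone 7. Its C2–C7 bond is cut by Baeyer–Villiger oxidation with retention, turning an all-carbon quaternary centre into the tertiary carbinol C7 (seven-membered lactone 8, then opened).
4. That carbocycle with both methyl groups is 2,4-dimethylphenol: Birch reduction gives a regiodefined silyl enol ether, enantioselective Pd allylation sets C7, and cross-metathesis/hydrogenation completes the C16 chain.
5. Ring order: benzene ring (purchased) → cyclohexenone → seven-membered lactone (step 6) → open chain (step 7) → five-membered lactone (step 8).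

Key step: step 8

Assumption: the L-sorbose-derived enantiomer of the fructose-type epoxidation ketone (1,2:4,5-di-O-isopropylidene-β-L-erythro-2,3-hexodiulo-2,6-pyranose) is taken as an available catalyst.

**Route**

Step 1
Reactants: 1 2,4-dimethylphenol
Product: 2 tert-butyl(2,4-dimethylphenoxy)dimethylsilane
Conditions: TBSCl, imidazole, DMF, rt
Reagents that add atoms: tert-butyldimethylsilyl chloride, CC(C)(C)[Si](C)(C)Cl
Why: O-silylation of the phenol (silyl ether formation) installs a group that should survive dissolving-metal reduction and later serves as the fluoride-labile enol ether handle.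

Step 2
Reactants: 2 tert-butyl(2,4-dimethylphenoxy)dimethylsilane
Product: 3 tert-butyl[(2,4-dimethylcyclohexa-1,4-dien-1-yl)oxy]dimethylsilane
Conditions: Li, liquid NH3/THF, t-BuOH, −78 → −33 °C; solid NH4Cl, pentane extraction
Reagents that add atoms: none
Why: Birch reduction of the electron-rich aryl silyl ether protonates the two unsubstituted positions ortho and meta to oxygen, so the oxygen-bearing carbon and both methyl-bearing carbons stay sp2 and a single tetrasubstituted silyl enol ether (the enolate equivalent at the methyl-bearing α-carbon) should result.

Step 3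
Reactants: 3 tert-butyl[(2,4-dimethylcyclohexa-1,4-dien-1-yl)oxy]dimethylsilane
Product: 4 (6R)-4,6-dimethyl-6-(prop-2-en-1-yl)cyclohex-3-en-1-one
Conditions: diallyl carbonate, Pd2(dba)3 (2.5 mol%), (S)-t-Bu-PHOX (6 mol%), tetrabutylammonium difluorotriphenylsilicate (35 mol%), THF, 25 °C
Reagents that add atoms: diallyl carbonate, C=CCOC(=O)OCC=C
Why: Enantioselective Tsuji allylation of a silyl enol ether, in which fluoride (then allyl alkoxide) unmasks the enolate and this attacks the allyl–Pd–phosphinooxazoline complex at the methyl-bearing carbon to create the all-carbon quaternary centre (future C7); the (S)-ligand is chosen because the enolate face it selects in the 2-methylcyclohexanone series corresponds here to the R descriptor.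

Step 4
Reactants: 4 (6R)-4,6-dimethyl-6-(prop-2-en-1-yl)cyclohex-3-en-1-one; 5 pentadec-1-ene
Product: 6 (6R)-6-(hexadec-2-en-1-yl)-4,6-dimethylcyclohex-3-en-1-one (E/Z mixture)
Conditions: 5 (3 equiv), second-generation Grubbs catalyst (3 mol%), CH2Cl2, 40 °C
Reagents that add atoms: none
Why: Olefin cross-metathesis of the monosubstituted allyl olefin with excess terminal alkene extends the chain to sixteen carbons while the trisubstituted ring olefin is too hindered to engage; the E/Z mixture is irrelevant because this double bond is saturated next.

Step 5
Reactants: 6 (6R)-6-(hexadec-2-en-1-yl)-4,6-dimethylcyclohex-3-en-1-one (E/Z mixture)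
Product: 7 (6R)-6-hexadecyl-4,6-dimethylcyclohex-3-en-1-one
Conditions: H2 (1 atm), RhCl(PPh3)3 (5 mol%), benzene, rt
Reagents that add atoms: none
Why: Chemoselective homogeneous hydrogenation with the bulky rhodium phosphine complex should reduce the disubstituted chain olefin much faster than the trisubstituted ring olefin and leave the ketone and the quaternary centre untouched.

Step 6
Reactants: 7 (6R)-6-hexadecyl-4,6-dimethylcyclohex-3-en-1-one
Product: 8 (7R)-7-hexadecyl-5,7-dimethyl-6,7-dihydrooxepin-2(3H)-one
Conditions: Me3SiOOSiMe3 (1.5 equiv), TMSOTf (10 mol%), CH2Cl2, −40 °C; pyridine quench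
Reagents that add atoms: bis(trimethylsilyl) peroxide, C[Si](C)(C)OO[Si](C)(C)C
Why: Baeyer–Villiger oxidation with a silyl peroxide, which adds to the activated ketone but cannot epoxidise the ring olefin; in the Criegee adduct the more substituted carbon C7 migrates to oxygen with retention, so the quaternary centre becomes the tertiary C7–O stereocentre and the C2–C7 bond is cleaved by ring expansion.

Step 7
Reactants: 8 (7R)-7-hexadecyl-5,7-dimethyl-6,7-dihydrooxepin-2(3H)-one
Product: 9 (3Z,6R)-6-hydroxy-4,6-dimethyldocos-3-enoic acid
Conditions: LiOH·H2O (3 equiv), THF/H2O, 40 °C; then 1 M HCl to pH 4, 0 °C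
Reagents that add atoms: lithium hydroxide, [Li+].[OH-]
Why: Saponification by acyl–oxygen cleavage leaves the C7–O bond and its configuration intact and releases the hydroxy acid, whose C4=C5 olefin keeps the Z geometry (C3 and C6 cis) imposed by the former ring.

Step 8
Reactants: 9 (3Z,6R)-6-hydroxy-4,6-dimethyldocos-3-enoic acid
Product: 11 (4S,5S)-4-hydroxy-5-[(2R)-2-hydroxy-2-methyloctadecyl]-5-methyloxolan-2-one, via epoxy acid 10 (not isolated)
Conditions: 1,2:4,5-di-O-isopropylidene-β-L-erythro-2,3-hexodiulo-2,6-pyranose (30 mol%), Oxone (2KHSO5·KHSO4·K2SO4), K2CO3, Bu4NHSO4, Na2B4O7/Na2EDTA buffer, MeCN/CH2(OMe)2/H2O, 0 °C; then aq. KHSO4 to pH 3, EtOAc, 0 °C → rt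
Reagents that add atoms: potassium peroxymonosulfate (KHSO5, active salt of Oxone), [K+].[O-]S(=O)(=O)OO
Why: The dioxirane formed from the L-series ketone and KHSO5 transfers oxygen to the C4=C5 olefin of the carboxylate of 9 through a spiro transition state (Shi asymmetric epoxidation), in which C3 and the C5 methyl act as the trans pair that the catalyst reads, so epoxide 10 should form under reagent control irrespective of the remote C7 centre. On acidification the C2 carboxyl attacks the protonated epoxide at tertiary C5 from the backside, and the O1–C5 bond so formed closes the five-membered lactone in a 5-endo epoxide opening while the epoxide oxygen stays on C4 as the hydroxyl. The closest known reaction types are the ketone-catalysed asymmetric epoxidation of trisubstituted olefins and the peracid hydroxylactonisation of β,γ-unsaturated acids, which runs through the same kind of epoxy acid. C4 is set by the catalyst (oxygen delivery to one olefin face) and C5 by stereospecific inversion, and because the olefin is Z the net anti addition places the C4 hydroxyl cis to C6, that is (4S,5S). The step needs attack at C5 and not C4, and by the carboxyl and not the C7 hydroxyl: C5 is the tertiary, cation-stabilising terminus, and each alternative would have to close a four-membered ring (β-lactone or oxetane) or attack the less substituted carbon. Mild acid is used so that the opening stays concerted and the tertiary C7 alcohol does not ionise.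

**Compound list**

1 | 2,4-dimethylphenol | Cc1ccc(O)c(C)c1 | starting material
2 | tert-butyl(2,4-dimethylphenoxy)dimethylsilane | Cc1ccc(O[Si](C)(C)C(C)(C)C)c(C)c1 | intermediate
3 | tert-butyl[(2,4-dimethylcyclohexa-1,4-dien-1-yl)oxy]dimethylsilane | CC1=CCC(O[Si](C)(C)C(C)(C)C)=C(C)C1 | intermediate
4 | (6R)-4,6-dimethyl-6-(prop-2-en-1-yl)cyclohex-3-en-1-one | C=CC[C@@]1(C)C(=O)CC=C(C)C1 | intermediate
5 | pentadec-1-ene | C=CCCCCCCCCCCCCC | starting material
6 | (6R)-6-(hexadec-2-en-1-yl)-4,6-dimethylcyclohex-3-en-1-one (E/Z mixture) | CCCCCCCCCCCCCC=CC[C@@]1(C)C(=O)CC=C(C)C1 | intermediate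
7 | (6R)-6-hexadecyl-4,6-dimethylcyclohex-3-en-1-one | CCCCCCCCCCCCCCCC[C@@]1(C)C(=O)CC=C(C)C1 | intermediate
8 | (7R)-7-hexadecyl-5,7-dimethyl-6,7-dihydrooxepin-2(3H)-one | CCCCCCCCCCCCCCCC[C@@]1(C)OC(=O)CC=C(C)C1 | intermediate
9 | (3Z,6R)-6-hydroxy-4,6-dimethyldocos-3-enoic acid | CCCCCCCCCCCCCCCC[C@@](C)(O)C/C(C)=C\CC(=O)O | intermediate
10 | 2-[(2S,3R)-3-[(2R)-2-hydroxy-2-methyloctadecyl]-3-methyloxiran-2-yl]acetic acid | CCCCCCCCCCCCCCCC[C@@](C)(O)C[C@@]1(C)O[C@H]1CC(=O)O | intermediate (not isolated)
11 | (4S,5S)-4-hydroxy-5-[(2R)-2-hydroxy-2-methyloctadecyl]-5-methyloxolan-2-one | CCCCCCCCCCCCCCCC[C@@](C)(O)C[C@]1(C)OC(=O)C[C@@H]1O | target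

**Summary**

Total step count: 8. Longest linear sequence: 8 steps (from 1).

**Steps most likely to fail**

Step 8. The chiral dioxirane may discriminate the olefin faces poorly, because this Z-type trialkyl olefin carries the bulky C6 branch where the catalyst usually meets a small group; partial ionisation at C5 during the acid-triggered opening would erode stereospecificity further. Fallback: catalyst control is given up in favour of separation. Hydroxy acid 9 is treated with mCPBA (CH2Cl2, NaHCO3, 0 °C → rt), a peracid hydroxylactonisation in which the epoxy acids close through the same O1–C5 anti opening. Both olefin faces react, so target 11 should form together with its (4R,5R) diastereomer F1; the two differ as diastereomers because of C7 and are separated by chromatography. The fallback sets out from 9 and returns at 11.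

Step 6. The allylic methylene C3 may migrate instead of C7, the Lewis acid may fragment the Criegee adduct at the tertiary migrating carbon, or the tertiary alkyl–oxygen bond of the product may ionise. Fallback: the olefin is deliberately over-oxidised and then restored. Ketone 7 is treated with excess mCPBA (NaHCO3, CH2Cl2, rt). This first gives epoxy ketone F2, in which C3 is no longer allylic and is a poor migrating group. Continued Baeyer–Villiger oxidation without Lewis acid should then give epoxy lactone F3 (both epoxide faces, which does not matter). Deoxygenation of F3 with dimethyl diazomalonate and Rh2(OAc)4 (toluene, reflux) regenerates the olefin, which the seven-membered ring forces to be Z. The fallback sets out from 7 and returns at 8.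

Step 3. The free ammonium enolate may exchange protons with the product, whose C2 methylene is both α to the carbonyl and allylic, leading to regioisomeric or double allylation; the bulky silyl enol ether may also unmask sluggishly, and enantiofacial control may be incomplete. Fallback: the intermolecular fluoride-triggered mode is replaced by the intramolecular decarboxylative mode. Silyl enol ether 3 is cleaved with KOt-Bu (THF, 0 °C) to potassium dienolate F4, which is O-acylated with allyl chloroformate (−78 °C) to allyl enol carbonate F5. Treatment of F5 with Pd2(dba)3 and (S)-t-Bu-PHOX (THF, 25 °C) effects decarboxylative asymmetric allylic alkylation within a tight ion pair, which should preserve the enolate regiochemistry. The fallback sets out from 3 and returns at 4.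

**Further compounds**

F1 | step 8 | (4R,5R)-4-hydroxy-5-[(2R)-2-hydroxy-2-methyloctadecyl]-5-methyloxolan-2-one | CCCCCCCCCCCCCCCC[C@@](C)(O)C[C@@]1(C)OC(=O)C[C@H]1O
F2 | step 6 | (4R)-4-hexadecyl-4,6-dimethyl-7-oxabicyclo[4.1.0]heptan-3-one (both epoxide faces) | CCCCCCCCCCCCCCCC[C@@]1(C)C(=O)CC2OC2(C)C1
F3 | step 6 | (5R)-5-hexadecyl-5,7-dimethyl-4,8-dioxabicyclo[5.1.0]octan-3-one (both epoxide faces) | CCCCCCCCCCCCCCCC[C@@]1(C)OC(=O)CC2OC2(C)C1
F4 | step 3 | potassium 2,4-dimethylcyclohexa-1,4-dien-1-olate | CC1=C([O-])CC=C(C)C1.[K+]
F5 | step 3 | allyl 2,4-dimethylcyclohexa-1,4-dien-1-yl carbonate | C=CCOC(=O)OC1=C(C)CC(C)=CC1
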